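The route rests on cutting the sp2–sp2 single bond C14–C15, between the trisubstituted C13=C14 alkene and the central C15=C15′ alkene. The cut exploits the fact that C15′ through ring B (the unoxygenated trimethylcyclohexene) is the intact skeleton of all-trans-retinal, so only one CH, C15, is missing. In one flask, lithiated bis(pinacolato)borylmethane turns retinal into the (E)-C21 pentaenyl boronate (boron–Wittig). The surviving boron is then spent in a stereoretentive Suzuki–Miyaura coupling at C14 of a C19 tetraenyl iodide that already carries ring A and its (3R)-oleate. The precursors are thus an aldehyde, a one-carbon gem-diboron linchpin and a vinyl iodide, and the coupling delivers the target directly.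

Key step: step 9

Remark: carotenoid numbering is used (ring A = C1–C6 with the ester at C3, chain C7–C15, primed numbers for the retinal-derived half, ring B = C1′–C6′). Enantiopure (4R,6R)-actinol is taken as a purchasable industrial intermediate, and all polyene steps run under argon in dim light.

Step 1
Reactants: 1 (4R,6R)-4-hydroxy-2,2,6-trimethylcyclohexanone (actinol); 2 oleoyl chloride
Product: 3 (1R,3R)-3,5,5-trimethyl-4-oxocyclohexyl oleate
Conditions: pyridine, DMAP (cat.), CH2Cl2, 0 °C to rt
Reagents that add atoms: none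
Why: DMAP-catalysed acyl transfer to the unhindered secondary alcohol breaks no bond at the carbinol carbon, so the 4R centre (future C3) is kept, and the ester serves as the only hydroxyl protection the route needs.

Step 2
Reactants: 3 (1R,3R)-3,5,5-trimethyl-4-oxocyclohexyl oleate
Product: 4 (1R)-3,5,5-trimethyl-4-(trifluoromethylsulfonyloxy)cyclohex-3-en-1-yl oleate (ring A enol triflate)
Conditions: Tf2O, 2,6-di-tert-butyl-4-methylpyridine, CH2Cl2, 0 °C to rt
Reagents that add atoms: triflic anhydride O=S(=O)(OS(=O)(=O)C(F)(F)F)C(F)(F)F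
Why: Enol triflation with Tf2O and a non-nucleophilic hindered pyridine gives one tetrasubstituted enol triflate (the C5=C6 alkene), because the ketone can lose a proton only from the CH(CH3) carbon while its other α-carbon is quaternary; the now superfluous methyl-bearing stereocentre is erased, and the absence of strong base spares the enolisable ester and the Z-alkene.

Step 3
Reactants: 5 (E)-3-methylpent-2-en-4-yn-1-ol
Product: 6 (2E,4E)-3-methyl-5-(tributylstannyl)penta-2,4-dien-1-ol
Conditions: Bu3SnH (slow addition), Pd2(dba)3 (cat.), Cy3P·HBF4 (cat.), iPr2NEt (cat.), CH2Cl2, 0 °C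
Reagents that add atoms: tributyltin hydride CCCC[SnH](CCCC)CCCC
Why: In this palladium-catalysed syn-hydrostannation of a terminal alkyne the bulky, electron-rich Cy3P ligand directs tin to the terminal carbon, so the (E)-β-stannane (future 7E alkene) should dominate, while the 9E alkene comes with the starting material.

Step 4
Reactants: 4 ring A enol triflate; 6 (2E,4E)-3-methyl-5-(tributylstannyl)penta-2,4-dien-1-ol
Product: 7 (1R)-4-[(1E,3E)-5-hydroxy-3-methylpenta-1,3-dienyl]-3,5,5-trimethylcyclohex-3-en-1-yl oleate (C15 alcohol)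
Conditions: Pd2(dba)3 (cat.), AsPh3 (cat.), LiCl (3 equiv), NMP, 50–60 °C
Reagents that add atoms: none
Why: This is a Stille coupling of a vinyl triflate in which LiCl and the weakly bound AsPh3 ligand in NMP speed up transmetallation enough for the doubly flanked 2,6,6-trimethylcyclohexenyl triflate class; the C6–C7 bond forms with retention of the stannane geometry, and the neutral medium spares the ester, the free alcohol and C3.

Step 5
Reactants: 7 C15 alcohol
Product: 8 [(2E,4E)-3-methyl-5-[(4R)-2,6,6-trimethyl-4-oleoyloxycyclohex-1-enyl]penta-2,4-dienyl]triphenylphosphonium bromide (C15 Wittig salt)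
Conditions: Ph3P·HBr, CH2Cl2, 0 °C to rt
Reagents that add atoms: triphenylphosphine hydrobromide [Br-].c1ccc(cc1)[PH+](c1ccccc1)c1ccccc1
Why: In this acid-mediated SN1-type phosphonium salt formation, protonation and loss of water give a cation conjugated with ring A that PPh3 captures at the unhindered primary terminus C11; this is the standard entry to C15 carotenoid Wittig salts, and the conditions are too mild to cleave the ester.

Step 6
Reactants: 9 propargyl alcohol
Product: 11 (E)-3-iodo-2-methylprop-2-en-1-ol, via alkenylalane 10 (not isolated)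
Conditions: Me3Al (3 equiv), Cp2ZrCl2 (0.25 equiv), CH2Cl2, 0 °C to rt; then I2, THF, −30 to 0 °C; aq K2CO3
Reagents that add atoms: trimethylaluminium C[Al](C)C; iodine [I][I]
Why: Zirconium-catalysed methylalumination (Negishi carboalumination) adds methyl and aluminium syn across the alkyne with aluminium at the terminal carbon, and iodinolysis with retention fixes the E geometry that becomes 13E.

Step 7
Reactants: 11 (E)-3-iodo-2-methylprop-2-en-1-ol
Product: 12 (E)-3-iodo-2-methylprop-2-enal
Conditions: activated MnO2 (excess), CH2Cl2, rt, dark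
Reagents that add atoms: none
Why: Allylic alcohol oxidation with activated MnO2 is selective and neutral and does not isomerise or cleave the vinyl iodide.

Step 8
Reactants: 8 C15 Wittig salt; 12 (E)-3-iodo-2-methylprop-2-enal
Product: 14 (1R)-4-[(1E,3E,5E,7E)-8-iodo-3,7-dimethylocta-1,3,5,7-tetraenyl]-3,5,5-trimethylcyclohex-3-en-1-yl oleate (C19 tetraenyl iodide), via phosphorus ylide 13 (not isolated)
Conditions: NaN(SiMe3)2 (1.0 equiv), THF, −78 °C; then 12, −78 to 0 °C; chromatography
Reagents that add atoms: none
Why: In this Wittig olefination the semistabilised allylic ylide 13 forms selectively because the phosphonium α-protons are far more acidic than those of the ester; it attacks the aldehyde of 12 in 1,2 fashion and should give mainly the 11E alkene, the congested 11Z isomer is removed by chromatography, and the 13E vinyl iodide geometry sits in the aldehyde partner and is not touched.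

Step 9
Reactants: 15 all-trans-retinal; 14 C19 tetraenyl iodide
Product: 17 (3R)-β-cryptoxanthin oleate, via C21 pentaenyl boronate 16 (not isolated)
Conditions: CH2(Bpin)2, LiTMP (lithium 2,2,6,6-tetramethylpiperidide), THF, 0 °C; 15 (slight excess over the carbanion), −78 °C to rt; then degassed aq K3PO4, 14, Pd(OAc)2 (5 mol %), SPhos (10 mol %), rt, dark
Reagents that add atoms: bis(pinacolato)borylmethane CC1(C)OB(CB2OC(C)(C)C(C)(C)O2)OC1(C)C
Why: LiTMP deprotonates CH2(Bpin)2, the boron-stabilised carbanion adds 1,2 to the C15′ aldehyde of 15, and syn B–O elimination from the β-boryl alkoxide (boron–Wittig olefination) should give 16 with 15E geometry because the remaining Bpin and the polyenyl group sit anti in the eliminating conformer. After the aqueous phosphate quench, zerovalent palladium formed from Pd(OAc)2 and SPhos inserts into the C14–iodine bond of 14, the base-activated boronate transfers C15, and reductive elimination forges C14–C15, each event with retention of alkene geometry. The closest known reaction type is the Suzuki–Miyaura union of polyenyl halides with polyenyl boronates used for retinoid and carotenoid chains, here telescoped with the known aldehyde-to-vinylboronate olefination. No ring is closed and no stereocentre is created: 13E is inherited from the carboalumination-derived iodide, 15E from the boron–Wittig stage, and C3 in ring A is remote and untouched. The step needs chemoselectivity for one C(sp2)–iodine bond in the presence of the ester, the isolated Z-alkene of the oleate and both polyene chains; this is secured by the fast room-temperature oxidative addition of a vinyl iodide, the absence of any other halide or pseudohalide, and the mild phosphate base. Quenching the carbanion before 14 is added protects the ester from nucleophilic attack.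

Compound list
1 | (4R,6R)-4-hydroxy-2,2,6-trimethylcyclohexanone (actinol) | O[C@@H]1C[C@@H](C)C(=O)C(C)(C)C1 | starting material
2 | oleoyl chloride, (Z)-octadec-9-enoyl chloride | CCCCCCCC/C=C\CCCCCCCC(=O)Cl | starting material
3 | (1R,3R)-3,5,5-trimethyl-4-oxocyclohexyl oleate | CCCCCCCC/C=C\CCCCCCCC(=O)O[C@@H]1C[C@@H](C)C(=O)C(C)(C)C1 | intermediate
4 | (1R)-3,5,5-trimethyl-4-(trifluoromethylsulfonyloxy)cyclohex-3-en-1-yl oleate | CCCCCCCC/C=C\CCCCCCCC(=O)O[C@@H]1CC(C)=C(OS(=O)(=O)C(F)(F)F)C(C)(C)C1 | intermediate
5 | (E)-3-methylpent-2-en-4-yn-1-ol | OC/C=C(C)/C#C | starting material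
6 | (2E,4E)-3-methyl-5-(tributylstannyl)penta-2,4-dien-1-ol | OC/C=C(C)/C=C/[Sn](CCCC)(CCCC)CCCC | intermediate
7 | (1R)-4-[(1E,3E)-5-hydroxy-3-methylpenta-1,3-dienyl]-3,5,5-trimethylcyclohex-3-en-1-yl oleate | CCCCCCCC/C=C\CCCCCCCC(=O)O[C@@H]1CC(C)=C(/C=C/C(C)=C/CO)C(C)(C)C1 | intermediate
8 | [(2E,4E)-3-methyl-5-[(4R)-2,6,6-trimethyl-4-oleoyloxycyclohex-1-enyl]penta-2,4-dienyl]triphenylphosphonium bromide | CCCCCCCC/C=C\CCCCCCCC(=O)O[C@@H]1CC(C)=C(/C=C/C(C)=C/C[P+](c2ccccc2)(c2ccccc2)c2ccccc2)C(C)(C)C1.[Br-] | intermediate
9 | propargyl alcohol | OCC#C | starting material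
10 | dimethylaluminium alkoxide of (E)-3-(dimethylalumanyl)-2-methylprop-2-en-1-ol | C[Al](C)/C=C(C)/CO[Al](C)C | intermediate
11 | (E)-3-iodo-2-methylprop-2-en-1-ol | OC/C(C)=C/I | intermediate
12 | (E)-3-iodo-2-methylprop-2-enal | O=C/C(C)=C/I | intermediate
13 | triphenylphosphonium ylide of 8 | CCCCCCCC/C=C\CCCCCCCC(=O)O[C@@H]1CC(C)=C(/C=C/C(C)=C/C=P(c2ccccc2)(c2ccccc2)c2ccccc2)C(C)(C)C1 | intermediate
14 | (1R)-4-[(1E,3E,5E,7E)-8-iodo-3,7-dimethylocta-1,3,5,7-tetraenyl]-3,5,5-trimethylcyclohex-3-en-1-yl oleate | CCCCCCCC/C=C\CCCCCCCC(=O)O[C@@H]1CC(C)=C(/C=C/C(C)=C/C=C/C(C)=C/I)C(C)(C)C1 | intermediate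
15 | all-trans-retinal | O=C/C=C(C)/C=C/C=C(C)/C=C/C1=C(C)CCCC1(C)C | starting material
16 | 2-[(1E,3E,5E,7E,9E)-4,8-dimethyl-10-(2,6,6-trimethylcyclohex-1-enyl)deca-1,3,5,7,9-pentaenyl]-4,4,5,5-tetramethyl-1,3,2-dioxaborolane | CC1(C)OB(/C=C/C=C(C)/C=C/C=C(C)/C=C/C2=C(C)CCCC2(C)C)OC1(C)C | intermediate
17 | (3R)-β,β-caroten-3-yl (Z)-octadec-9-enoate, (3R)-β-cryptoxanthin oleate | CCCCCCCC/C=C\CCCCCCCC(=O)O[C@@H]1CC(C)=C(/C=C/C(C)=C/C=C/C(C)=C/C=C/C=C(C)/C=C/C=C(C)/C=C/C2=C(C)CCCC2(C)C)C(C)(C)C1 | target

Total step count: 9. Longest linear sequence: 6 (steps 1, 2, 4, 5, 8, 9).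

Steps most likely to fail

Risk 1, step 9: protodeboronation of the unpurified boronate, palladium-induced E/Z isomerisation and oxidative degradation of the long polyene may outrun transmetallation. The fallback makes the same C14–C15 bond as an sp2–sp bond and corrects the oxidation level afterwards. It sets out from 15 and 14 and comes back at 17. Colvin rearrangement of 15 with lithiated trimethylsilyldiazomethane (Me3SiCHN2, LiN(iPr)2, THF, −78 °C to rt) would give the C21 tetraenyne F1. Sonogashira coupling of F1 with 14 (Pd(PPh3)4, CuI, iPr2NH, THF, rt) would give 15,15′-didehydro-β-cryptoxanthin oleate F2. Semihydrogenation with H2 over Pd/CaCO3 poisoned with Pb(OAc)2 and quinoline would give (15Z)-β-cryptoxanthin oleate F3. Warming F3 in heptane should relax the central Z-alkene to the all-E compound 17.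

Risk 2, step 8: poor E/Z selectivity at the new C11=C12 alkene and conjugate addition–elimination of the ylide at the iodo-enal may erode the step. The fallback reverses the polarity to a Horner–Wadsworth–Emmons olefination, which is inherently E-selective. It sets out from 7 and 11 and comes back at 14. MnO2 oxidation of 7 would give the C15 aldehyde F4. Appel bromination of 11 (CBr4, PPh3, CH2Cl2, 0 °C) would give (E)-3-bromo-1-iodo-2-methylprop-1-ene F5. Michaelis–Arbuzov reaction of F5 with P(OEt)3 would give diethyl [(E)-3-iodo-2-methylprop-2-enyl]phosphonate F6. Deprotonation of F6 with LiN(SiMe3)2 in THF at −78 °C and addition of F4 should deliver 14.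

Risk 3, step 2: sluggish O-sulfonylation of the hindered carbonyl may allow cationic methyl migration or acid-induced loss of the acyloxy group. The fallback traps a preformed lithium enolate on a substrate without an ester and acylates later. It sets out from 1 and comes back at 4. Silylation of 1 (TBSCl, imidazole, DMF) would give the actinol TBS ether F7. Treatment with LiN(iPr)2 and then PhNTf2 in THF (−78 °C to rt) would give the silyloxy enol triflate F8. HF·pyridine in THF would free the hydroxy enol triflate F9. Acylation of F9 with 2 (pyridine, DMAP, CH2Cl2) gives 4.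

Further compounds
F1 | step 9 | (3E,5E,7E,9E)-4,8-dimethyl-10-(2,6,6-trimethylcyclohex-1-enyl)deca-3,5,7,9-tetraen-1-yne | C#C/C=C(C)/C=C/C=C(C)/C=C/C1=C(C)CCCC1(C)C
F2 | step 9 | (3R)-15,15′-didehydro-β-cryptoxanthin oleate | CCCCCCCC/C=C\CCCCCCCC(=O)O[C@@H]1CC(C)=C(/C=C/C(C)=C/C=C/C(C)=C/C#C/C=C(C)/C=C/C=C(C)/C=C/C2=C(C)CCCC2(C)C)C(C)(C)C1
F3 | step 9 | (3R,15Z)-β-cryptoxanthin oleate | CCCCCCCC/C=C\CCCCCCCC(=O)O[C@@H]1CC(C)=C(/C=C/C(C)=C/C=C/C(C)=C/C=C\C=C(C)\C=C\C=C(C)\C=C\C2=C(C)CCCC2(C)C)C(C)(C)C1
F4 | step 8 | (1R)-3,5,5-trimethyl-4-[(1E,3E)-3-methyl-5-oxopenta-1,3-dienyl]cyclohex-3-en-1-yl oleate | CCCCCCCC/C=C\CCCCCCCC(=O)O[C@@H]1CC(C)=C(/C=C/C(C)=C/C=O)C(C)(C)C1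
F5 | step 8 | (E)-3-bromo-1-iodo-2-methylprop-1-ene | BrC/C(C)=C/I
F6 | step 8 | diethyl [(E)-3-iodo-2-methylprop-2-enyl]phosphonate | CCOP(=O)(C/C(C)=C/I)OCC
F7 | step 2 | (4R,6R)-4-(tert-butyldimethylsilyloxy)-2,2,6-trimethylcyclohexanone | CC(C)(C)[Si](C)(C)O[C@@H]1C[C@@H](C)C(=O)C(C)(C)C1
F8 | step 2 | (4R)-4-(tert-butyldimethylsilyloxy)-2,6,6-trimethylcyclohex-1-enyl triflate | CC(C)(C)[Si](C)(C)O[C@@H]1CC(C)=C(OS(=O)(=O)C(F)(F)F)C(C)(C)C1
F9 | step 2 | (4R)-4-hydroxy-2,6,6-trimethylcyclohex-1-enyl triflate | O[C@@H]1CC(C)=C(OS(=O)(=O)C(F)(F)F)C(C)(C)C1
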